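My neighbour charged 0.020 M of starting material in eta where I charged 0.0012 M in theta, and we both wanted to know what that does to the percentage of target.

    starting material + second chain carrier → by-product + first chain carrier (k1 = 12000 M⁻¹ s⁻¹)
    coupling partner → decomposed reagent (k2 = 9.7 × 10⁻⁴ s⁻¹)
    coupling partner + first chain carrier → target + second chain carrier (k3 = 1000 M⁻¹ s⁻¹)
    starting material + initiating radical → capped initiator + first chain carrier (k4 = 4.4 × 10⁵ M⁻¹ s⁻¹)
    initiator → 2 initiating radical (k5 = 0.0052 s⁻¹)
    2 idle radical → ended radicals (k6 = 6.7 × 10⁷ M⁻¹ s⁻¹)
    crystals ⇌ by-product, rate k7*(cs7 - [by-product]) while solid is left; crystals form when [by-product] > cs7 (cs7 = 7.5 mM, k7 = 0.38 s⁻¹)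
    2 first chain carrier → ended chains (k8 = 2.4 × 10⁶ M⁻¹ s⁻¹)
    transfer agent + first chain carrier → side product + idle radical (k9 = 3700 M⁻¹ s⁻¹)

in all of them: coupling partner 0.0800 M; transfer agent 1.00 mM; initiator 1.0 mM; time 20 min
- theta: starting material 0.0012 M
- epsilon: starting material 0.0025 M
- delta: starting material 0.0050 M
- alpha: starting material 0.010 M
- eta: starting material 0.020 M

- amount of target at the end, in percent of the starting material charged for theta, epsilon, delta, alpha, eta, in this order
- how that number moves from the first to the last of them (hardly changes / falls all the way / rises all the way / rises, then falls / falls, then rises)

- percentages count the starting material that a species holds: one ended chains counts as two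
- by-product is meant together with its crystals
- a doubled species enters its step squared and goes two at a time
- solid, in amounts per volume of the solution: crystals
- "hardly changes" means that all values lie within two and a half points (for a concentration: within two and a half percent of the largest)
- run time (theta): 20 min

I reckoned the small part that is lost, not the large part that is won. In the scheme, a starting material that reacts becomes a first chain carrier, and that carrier then either meets coupling partner and gives target, or dies by pairing or by transfer.

In the first instants of theta, the initiator, with a half-life of 2.2 min, fed radicals at 1.04 × 10⁻⁵ M s⁻¹. An initiating radical lasted about 0.00189 s before it met starting material, far shorter than that half-life, so the feed passed straight on to first chain carriers.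

For the middle of theta, I took c(first chain carrier) to stand at its steady state, where pairing and transfer together removed what the initiator fed, with the initiator, coupling partner and transfer agent at their charges. That gave 1.14 × 10⁻⁶ M. At that level in my reckoning for theta, a carrier coupled at 80.0 s⁻¹ and died at 9.15 s⁻¹, so coupling was faster than dying.

I call the leak the share of carriers that die, dying over dying plus coupling: 10.3%. Starting material stands nowhere in that fraction, so my reckoning gave one figure for the row, target near 89.7%, and a flat shape.

I expected the chain to stop with the starting material. At the starting rates it would go at 1.01 × 10⁻⁴ M s⁻¹, which would take the 0.0012 M of theta in about 11.8 s, shorter than the initiator's half-life, so I kept the starting rates for theta. The 0.020 M of eta would take about 197 s at those rates, longer than that half-life, so the same figure is rougher for eta.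

The forecast stood 1.1 percentage points above my figure at its first point, reading 90.8%, 90.4%, 90.6%, 90.8% and 91.5%, and it called the shape hardly changes: “so the number hardly changes”.

The flasks gave 90.8%, 90.3%, 90.2%, 90.3% and 91.0%, and the shape was hardly changes. At the end of theta, target stood beside side product at 4.15% and ended chains at 5.01%, each in percent of the starting material charged. Against my leak of 10.3%, those two losses came to 9.16% in theta. In eta, with side product at 3.42% and ended chains at 5.63%, they came to 9.05%.

The numbers belong to no real substance; the rest is arithmetic.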